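## Retrosynthetic overview

1. Numbering: isochromanone C1 (lactone C=O), O2, C3, C4, C4a, C5–C8, C8a. Ring A is the arene and ring B the lactone. The side chain runs C1', C2', C3', C4', and C4' bears the O-succinyl group and CH3.
2. Structural feature used: in ring B the pair C4–C3 lies between aryl carbon C4a and oxygen O2 of a carboxyl group (C1) on the adjacent aryl carbon C8a, and C3 continues into C1'–C2'. C4=C3–C1'=C2' can therefore be read as a terminal 1,3-diene, and C4a/C8a–C1 as a 2-iodobenzoic acid.
3. Key disconnection: C4a–C4 and O2–C3 are cut together by a ligand-controlled, palladium-catalysed diene heteroannulation. This gives 2-iodo-3,6-dimethoxybenzoic acid and a (2R,4E)-hepta-4,6-dien-2-yl tert-butyl succinate that already holds C4' and the ester arm.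
4. The iodo acid comes from 2,5-dimethoxybenzoic acid by directed ortho-metalation. The diene comes from (R)-pent-4-yn-2-ol by esterification, hydroboration and vinylation.
5. Ring order: ring A is bought and ring B is the only ring made (step 5). The C1'=C2' alkene is then saturated, and one BBr3 step frees both phenols and the acid.

Key step: step 5

Assumption: the sense of induction of the chiral ligand cannot be predicted for a carboxylate nucleophile. The ligand is 1,1'-binaphthyl-2,2'-diyl N,N-bis(1-phenylethyl)phosphoramidite (the diastereomer whose axis is opposite in descriptor to both benzylic centres), and the enantiomer that favours 10 over its C3 epimer is chosen from a first run.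

Assumption: (R)-pent-4-yn-2-ol is bought in high enantiomeric purity.

Remark: the succinate terminus is carried as a tert-butyl ester. It withstands the basic palladium steps, lets the allylic lactone be hydrogenated without palladium on carbon, and is lost in the same BBr3 step as the methyl ethers.

## Route

Step 1
Reactants: 1 2,5-dimethoxybenzoic acid
Product: 3 2-iodo-3,6-dimethoxybenzoic acid, via dilithio benzoate 2 (not isolated)
Conditions: s-BuLi (2.2 equiv), TMEDA (2.2 equiv), THF, −78 °C; I2, THF, −78 °C → rt; aq Na2S2O3, then HCl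
Reagents that add atoms: iodine, [I][I]
Why: Directed ortho-metalation of an unprotected benzoic acid should work because C6 of 1 is the only position ortho to the lithium carboxylate and is also ortho to the 5-methoxy group, so both directing groups point the base at the same hydrogen and iodine traps the aryl lithium.

Step 2
Reactants: 4 (R)-pent-4-yn-2-ol; 5 4-(tert-butoxy)-4-oxobutanoic acid
Product: 6 tert-butyl (2R)-pent-4-yn-2-yl butanedioate
Conditions: DCC, DMAP (cat.), CH2Cl2, 0 °C → rt
Reagents that add atoms: none
Why: Steglich esterification acylates the alcohol oxygen without touching the C–O bond at the stereocentre, so the (R) configuration that becomes C4' is kept.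

Step 3
Reactants: 6 tert-butyl (2R)-pent-4-yn-2-yl butanedioate
Product: 7 tert-butyl (2R,4E)-5-(4,4,5,5-tetramethyl-1,3,2-dioxaborolan-2-yl)pent-4-en-2-yl butanedioate
Conditions: pinacolborane (1.3 equiv), Cp2ZrHCl (10 mol %), Et3N (10 mol %), neat, 60 °C
Reagents that add atoms: pinacolborane, CC1(C)OBOC1(C)C
Why: Cp2ZrHCl-catalysed hydroboration of a terminal alkyne is a syn, anti-Markovnikov addition that should give only the (E)-alkenyl boronate and leave both esters untouched.

Step 4
Reactants: 7 tert-butyl (2R,4E)-5-(4,4,5,5-tetramethyl-1,3,2-dioxaborolan-2-yl)pent-4-en-2-yl butanedioate; 8 vinyl bromide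
Product: 9 tert-butyl (2R,4E)-hepta-4,6-dien-2-yl butanedioate
Conditions: vinyl bromide (1 M in THF, 3 equiv), Pd(PPh3)4 (5 mol %), K3PO4 (3 equiv), THF/H2O 10:1, 50 °C, sealed tube, trace BHT
Reagents that add atoms: none
Why: Suzuki–Miyaura coupling of an alkenyl boronate with an alkenyl bromide proceeds with retention of the E geometry, and the phosphate base is mild enough for the two esters.

Step 5
Reactants: 3 2-iodo-3,6-dimethoxybenzoic acid; 9 tert-butyl (2R,4E)-hepta-4,6-dien-2-yl butanedioate
Product: 10 tert-butyl (2R,4E)-5-[(3S)-5,8-dimethoxy-1-oxoisochroman-3-yl]pent-4-en-2-yl butanedioate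
Conditions: 3 (1.2 equiv), Pd2(dba)3·CHCl3 (2.5 mol %), phosphoramidite (11 mol %, enantiomer chosen for (3S)-10), K2CO3 (2 equiv), DMF, 70 °C, Ar
Reagents that add atoms: none
Why: Proposed new method: oxidative addition of the C–I bond of 3 to zerovalent palladium and exchange of iodide for the neighbouring carboxylate give an aryl palladium carboxylate, which adds syn across the terminal C6=C7 alkene of 9 with the aryl group going to the unsubstituted carbon (C4a–C4), leaving a syn,syn allyl palladium over C3, C1' and C2'. The closest known reaction is the Larock heteroannulation of 1,3-dienes with 2-iodobenzoic acids under achiral palladium catalysts, and the ligand-controlled enantioselective form is established only for 2-halophenols and 2-iodoanilines, so enantiocontrol with a carboxylate is the untested part. Ring B closes by 6-exo attack of the carboxylate oxygen on the near allyl terminus C3 (O2–C3), because attack at C2' would need an eight-membered lactone, so ring size secures the regiochemistry and the syn,syn allyl leaves an E alkene that is removed later. C3 is controlled by the phosphoramidite alone: it chooses the face of the terminal alkene at insertion, and a 1,3-disubstituted allyl cannot change face by sigma–pi interconversion without passing into anti isomers, so that face should be handed on to the C–O bond, while C4' is too remote to have any influence. A monodentate ligand is chosen because the chelating carboxylate fills one site and the diene needs another, silver salts are left out because electron-rich 2,6-disubstituted benzoic acids lose CO2 in their presence, and the homoallylic succinate is not ionised by zerovalent palladium. Because 9 is a single enantiomer, the selectivity appears as a ratio of C3 epimers that can be read by NMR or HPLC and improved by chromatography.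

Step 6
Reactants: 10 tert-butyl (2R,4E)-5-[(3S)-5,8-dimethoxy-1-oxoisochroman-3-yl]pent-4-en-2-yl butanedioate
Product: 11 tert-butyl (2R)-5-[(3R)-5,8-dimethoxy-1-oxoisochroman-3-yl]pentan-2-yl butanedioate
Conditions: H2 (1–4 atm), RhCl(PPh3)3 (10 mol %), toluene/EtOH 1:1, rt
Reagents that add atoms: none
Why: Homogeneous hydrogenation with RhCl(PPh3)3 should saturate the disubstituted alkene without hydrogenolysis of the allylic C3–O2 bond and without moving the alkene toward C3 (both are risks over palladium on carbon), so C3 keeps its arrangement and only its label changes from S to R.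

Step 7
Reactants: 11 tert-butyl (2R)-5-[(3R)-5,8-dimethoxy-1-oxoisochroman-3-yl]pentan-2-yl butanedioate
Product: 12 4-{[(2R)-5-[(3R)-5,8-dihydroxy-1-oxoisochroman-3-yl]pentan-2-yl]oxy}-4-oxobutanoic acid (target)
Conditions: BBr3 (6 equiv), CH2Cl2, −78 → 0 °C; H2O, 0 °C; work-up under Ar
Reagents that add atoms: none
Why: BBr3 ether cleavage should take the 8-methoxy group first (chelation to the C1 carbonyl), then the 5-methoxy group and the acid-labile tert-butyl ester, while the secondary alkyl–oxygen bonds of the lactone and the succinate react much more slowly at or below 0 °C and neither stereocentre is touched.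

## Compound list

1 | 2,5-dimethoxybenzoic acid | COc1ccc(OC)c(C(=O)O)c1 | starting material
2 | lithium 2-lithio-3,6-dimethoxybenzoate | [Li]c1c(OC)ccc(OC)c1C(=O)O[Li] | intermediate
3 | 2-iodo-3,6-dimethoxybenzoic acid | OC(=O)c1c(OC)ccc(OC)c1I | intermediate
4 | (R)-pent-4-yn-2-ol | C[C@H](CC#C)O | starting material
5 | 4-(tert-butoxy)-4-oxobutanoic acid | OC(=O)CCC(=O)OC(C)(C)C | starting material
6 | tert-butyl (2R)-pent-4-yn-2-yl butanedioate | C[C@H](CC#C)OC(=O)CCC(=O)OC(C)(C)C | intermediate
7 | tert-butyl (2R,4E)-5-(4,4,5,5-tetramethyl-1,3,2-dioxaborolan-2-yl)pent-4-en-2-yl butanedioate | C[C@H](C/C=C/B1OC(C)(C)C(C)(C)O1)OC(=O)CCC(=O)OC(C)(C)C | intermediate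
8 | vinyl bromide | C=CBr | starting material
9 | tert-butyl (2R,4E)-hepta-4,6-dien-2-yl butanedioate | C[C@H](C/C=C/C=C)OC(=O)CCC(=O)OC(C)(C)C | intermediate
10 | tert-butyl (2R,4E)-5-[(3S)-5,8-dimethoxy-1-oxoisochroman-3-yl]pent-4-en-2-yl butanedioate | C[C@H](C/C=C/[C@@H]1Cc2c(OC)ccc(OC)c2C(=O)O1)OC(=O)CCC(=O)OC(C)(C)C | intermediate
11 | tert-butyl (2R)-5-[(3R)-5,8-dimethoxy-1-oxoisochroman-3-yl]pentan-2-yl butanedioate | C[C@H](CCC[C@@H]1Cc2c(OC)ccc(OC)c2C(=O)O1)OC(=O)CCC(=O)OC(C)(C)C | intermediate
12 | 4-{[(2R)-5-[(3R)-5,8-dihydroxy-1-oxoisochroman-3-yl]pentan-2-yl]oxy}-4-oxobutanoic acid | C[C@H](CCC[C@@H]1Cc2c(O)ccc(O)c2C(=O)O1)OC(=O)CCC(=O)O | target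

Total step count: 7
Longest linear sequence: 6 (steps 2, 3, 4, 5, 6 and 7, from 4)

## Steps most likely to fail

**Step 5 (Proposed new method).**
- What may go wrong: weak facial selection at the insertion.
- Loss of a hydrogen from C4 or C3' of the allyl palladium could take the reaction to Heck-type polyenes.
- The hindered acid could lose CO2 or iodine before insertion.
- The allylic lactone could be re-ionised by zerovalent palladium.

The fallback uses known chemistry only, sets out from 3 and comes back at 11. C3 is taken from a resolved epoxide, and ring B is closed by aryl-metal epoxide opening and lactonisation.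

3 is methylated (MeI, K2CO3, DMF) to methyl 2-iodo-3,6-dimethoxybenzoate F1. Separately, (R)-propylene oxide is opened with but-3-enylmagnesium bromide and CuI (THF, −30 °C) to (R)-hept-6-en-2-ol F2. This is silylated (TBSCl, imidazole) to tert-butyl[(2R)-hept-6-en-2-yloxy]dimethylsilane F3. mCPBA then gives the epoxide as a mixture of epimers, tert-butyldimethyl{[(2R)-5-(oxiran-2-yl)pentan-2-yl]oxy}silane F4.

Hydrolytic kinetic resolution with (R,R)-(salen)Co(OAc) (salen = N,N'-bis(3,5-di-tert-butylsalicylidene)-1,2-cyclohexanediamine dianion) and 0.55 equiv of water hydrolyses the (S)-epoxide. It should leave tert-butyldimethyl{[(2R)-5-[(2R)-oxiran-2-yl]pentan-2-yl]oxy}silane F5. The other epimer becomes (2S,6R)-6-(tert-butyldimethylsilyloxy)heptane-1,2-diol F6, which is removed by chromatography.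

Iodine–magnesium exchange on F1 (i-PrMgCl·LiCl, THF, −40 °C) gives methyl 2-(chloromagnesio)-3,6-dimethoxybenzoate F7. With CuI (20 mol %, −30 → 0 °C) this opens F5 at its CH2 terminus. The alkoxide closes on the methyl ester to (3R)-3-[(4R)-4-(tert-butyldimethylsilyloxy)pentyl]-5,8-dimethoxyisochroman-1-one F8. n-Bu4NF in THF gives (3R)-3-[(4R)-4-hydroxypentyl]-5,8-dimethoxyisochroman-1-one F9, and Steglich esterification of F9 with 5 gives 11.

**Step 7.**
- What may go wrong: the excess Lewis acid could cleave the secondary alkyl–oxygen bonds of the succinate or the lactone.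
- Demethylation at C5 could be incomplete.
- The released tert-butyl group could alkylate ring A.
- The hydroquinone could be oxidised by air during work-up.

The fallback sets out from 11 and comes back at 12. It uses the para relation of the two ethers instead of a Lewis acid.

Oxidative demethylation with (NH4)2Ce(NO3)6 (MeCN/H2O, 0 °C) should give tert-butyl (2R)-5-[(3R)-1,5,8-trioxo-3,4,5,8-tetrahydro-1H-isochromen-3-yl]pentan-2-yl butanedioate F10. This quinone is reduced at once with aqueous Na2S2O4 to tert-butyl (2R)-5-[(3R)-5,8-dihydroxy-1-oxoisochroman-3-yl]pentan-2-yl butanedioate F11. CF3CO2H in CH2Cl2 at 0 °C then removes the tert-butyl group and gives 12.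

**Step 1.**
- What may go wrong: s-BuLi could add to the carboxylate.
- s-BuLi could displace the 2-methoxy group.
- Metalation of the poorly soluble lithium salt could be incomplete.

The fallback sets out from 1 and comes back at 3. It replaces the alkyllithium by a non-nucleophilic magnesium amide acting on an ester.

1 is converted with Boc2O, DMAP and t-BuOH into tert-butyl 2,5-dimethoxybenzoate F12. Ester-directed magnesiation with (TMP)2Mg·2LiCl (THF, 0 °C → rt) at the position between the ester and the methoxy group gives the aryl magnesium amide tert-butyl 3,6-dimethoxy-2-[(2,2,6,6-tetramethylpiperidin-1-yl)magnesio]benzoate F13. Iodine gives tert-butyl 2-iodo-3,6-dimethoxybenzoate F14, and CF3CO2H in CH2Cl2 gives 3.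

## Further compounds

F1 | step 5 | methyl 2-iodo-3,6-dimethoxybenzoate | COC(=O)c1c(OC)ccc(OC)c1I
F2 | step 5 | (R)-hept-6-en-2-ol | C[C@H](CCCC=C)O
F3 | step 5 | tert-butyl[(2R)-hept-6-en-2-yloxy]dimethylsilane | C[C@H](CCCC=C)O[Si](C)(C)C(C)(C)C
F4 | step 5 | tert-butyldimethyl{[(2R)-5-(oxiran-2-yl)pentan-2-yl]oxy}silane (epoxide epimers) | C[C@H](CCCC1CO1)O[Si](C)(C)C(C)(C)C
F5 | step 5 | tert-butyldimethyl{[(2R)-5-[(2R)-oxiran-2-yl]pentan-2-yl]oxy}silane | C[C@H](CCC[C@@H]1CO1)O[Si](C)(C)C(C)(C)C
F6 | step 5 | (2S,6R)-6-(tert-butyldimethylsilyloxy)heptane-1,2-diol | C[C@H](CCC[C@H](O)CO)O[Si](C)(C)C(C)(C)C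
F7 | step 5 | methyl 2-(chloromagnesio)-3,6-dimethoxybenzoate | COC(=O)c1c(OC)ccc(OC)c1[Mg]Cl
F8 | step 5 | (3R)-3-[(4R)-4-(tert-butyldimethylsilyloxy)pentyl]-5,8-dimethoxyisochroman-1-one | C[C@H](CCC[C@@H]1Cc2c(OC)ccc(OC)c2C(=O)O1)O[Si](C)(C)C(C)(C)C
F9 | step 5 | (3R)-3-[(4R)-4-hydroxypentyl]-5,8-dimethoxyisochroman-1-one | C[C@H](CCC[C@@H]1Cc2c(OC)ccc(OC)c2C(=O)O1)O
F10 | step 7 | tert-butyl (2R)-5-[(3R)-1,5,8-trioxo-3,4,5,8-tetrahydro-1H-isochromen-3-yl]pentan-2-yl butanedioate | C[C@H](CCC[C@@H]1CC2=C(C(=O)O1)C(=O)C=CC2=O)OC(=O)CCC(=O)OC(C)(C)C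
F11 | step 7 | tert-butyl (2R)-5-[(3R)-5,8-dihydroxy-1-oxoisochroman-3-yl]pentan-2-yl butanedioate | C[C@H](CCC[C@@H]1Cc2c(O)ccc(O)c2C(=O)O1)OC(=O)CCC(=O)OC(C)(C)C
F12 | step 1 | tert-butyl 2,5-dimethoxybenzoate | COc1ccc(OC)c(C(=O)OC(C)(C)C)c1
F13 | step 1 | tert-butyl 3,6-dimethoxy-2-[(2,2,6,6-tetramethylpiperidin-1-yl)magnesio]benzoate | CC1(C)CCCC(C)(C)N1[Mg]c1c(OC)ccc(OC)c1C(=O)OC(C)(C)C
F14 | step 1 | tert-butyl 2-iodo-3,6-dimethoxybenzoate | CC(C)(C)OC(=O)c1c(OC)ccc(OC)c1I
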